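Oxolane numbering used throughout: O1, C2 (aryl), C3 (CH2OH), C4 (aroyl), C5 (CH2). Cuts: first the aryl–C(=O) bond, to an aryllithium and a cis-fused γ-lactone that ties the C4 carboxyl to the C3 hydroxymethyl oxygen (a ring the target does not have); then O1–C5 and C3–C4 together, to a trans-2-aryl-3-vinyloxirane and methyl acrylate, the vinyl group standing in for CH2OH.
Enabling feature: in the oxolane ring O1 sits β to the C4 carbonyl (O1–C5H2–C4–C=O, an oxa-Michael pattern), and C3, next to the O1-bearing benzylic C2, is an allyl terminus once its substituent is vinyl. A π-allylpalladium alkoxide zwitterion from the vinyloxirane can therefore give O1 to C5 and take C4 at C3 in one catalytic event.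
Forward: aryl diene → oxirane → oxolane (the only ring of the target) → vinyl cleaved to CH2OH → temporary lactone ring → opened by the second aryl group to the hydroxy ketone → desilylation.
Stereochemistry: C2 from catalyst-controlled asymmetric epoxidation; C3 relayed from C2 in the cycloaddition (aryl and vinyl trans); C4 from the cis-fused lactone, which only the C3/C4-cis epimer can form, and kept when the lactone is opened at −78 °C.
Key step: step 4

Remark: the γ-hydroxy ketones 14 and 15 may rest partly as their cyclic hemiketals; they are drawn and named in the open form of the target.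
Abbreviation: Ar = 3,5-dimethoxy-4-[tri(propan-2-yl)silyloxy]phenyl (TIPS = tri(propan-2-yl)silyl).

Step 1
Reactants: 1 syringaldehyde (4-hydroxy-3,5-dimethoxybenzaldehyde)
Product: 2 3,5-dimethoxy-4-[tri(propan-2-yl)silyloxy]benzaldehyde
Conditions: TIPSCl (1.2 equiv), imidazole (2.5 equiv), DMF, rt
Reagents that add atoms: chlorotri(propan-2-yl)silane (TIPSCl), CC(C)[Si](Cl)(C(C)C)C(C)C
Why: Silyl ether formation on the phenol; the bulky silyl group, flanked by two methoxy groups, should survive the organolithium, buffered-basic oxidation, palladium, ozone, hydride and amidine-base steps and leave with fluoride at the end.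

Step 2
Reactants: 2 3,5-dimethoxy-4-[tri(propan-2-yl)silyloxy]benzaldehyde; 3 diethyl prop-2-en-1-ylphosphonate (diethyl allylphosphonate)
Product: 4 {4-[(1E)-buta-1,3-dien-1-yl]-2,6-dimethoxyphenoxy}tri(propan-2-yl)silane
Conditions: n-BuLi, THF, −78 °C; then 2; HMPA, −78 °C → rt
Reagents that add atoms: none
Why: Horner–Wadsworth–Emmons-type olefination with the α-lithiated allylphosphonate: addition through the α-carbon and HMPA-promoted loss of lithium diethyl phosphate should give the terminal 1,3-diene with the E geometry favoured by the conjugated, thermodynamically controlled elimination.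

Step 3
Reactants: 4 {4-[(1E)-buta-1,3-dien-1-yl]-2,6-dimethoxyphenoxy}tri(propan-2-yl)silane
Product: 5 (2R,3R)-2-Ar-3-ethenyloxirane (trans)
Conditions: 1,2:4,5-di-O-isopropylidene-β-D-erythro-2,3-hexodiulo-2,6-pyranose (D-fructose-derived ketone, 0.3 equiv), Oxone (2KHSO5·KHSO4·K2SO4), K2CO3, Bu4NHSO4, MeCN/CH2(OMe)2, aq. Na2B4O7 buffer (pH ≈ 10.5), 0 °C
Reagents that add atoms: potassium peroxymonosulfate (active salt of Oxone), [K+].[O-]S(=O)(=O)OO
Why: Shi epoxidation: the chiral dioxirane generated from the ketone and KHSO5 should epoxidise the electron-rich trans-disubstituted styrenyl alkene rather than the monosubstituted terminal one, and its spiro transition state sets both oxirane carbons as (2R,3R), as it does for simple trans-β-alkylstyrenes, which fixes the benzylic stereocentre that becomes C2 of the target; the buffered basic medium protects the acid-labile benzylic oxirane.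

Step 4
Reactants: 5 (2R,3R)-2-Ar-3-ethenyloxirane; 6 methyl acrylate (methyl prop-2-enoate)
Product: 7 methyl (3RS,4S,5S)-5-Ar-4-ethenyloxolane-3-carboxylate (aryl and vinyl trans; both epimers at the ester carbon)
Conditions: Pd2(dba)3·CHCl3 (2.5 mol %), Ph2PCH2CH2PPh2 (5.5 mol %), 6 (5 equiv), THF, 40 °C
Reagents that add atoms: none
Why: Proposed new method: zerovalent palladium ionises the allylic C–O bond of 5 with inversion to a zwitterionic π-allylpalladium alkoxide, whose oxygen adds to the CH2 terminus of methyl acrylate (oxa-Michael addition, forming O1–C5) and whose ester enolate then attacks the proximal allyl terminus anti to palladium (forming C3–C4) and releases the catalyst; the closest known reaction type is the palladium-catalysed formal [3+2] cycloaddition of vinyloxiranes with doubly activated alkenes, nitroalkenes and enones, and the extension to a singly ester-activated alkene is argued from the fast, reversible conjugate addition of alkoxides to acrylates and from the irreversible intramolecular capture of the ester enolate by the cationic allyl unit held next to it. The first bond is made intermolecularly and the oxolane then closes by a 5-exo-trig allylic alkylation (enolate carbon onto the allyl terminus, the remaining vinyl group exocyclic), which is preferred over the seven-membered closure at the distal terminus. The benzylic stereocentre (C2) is carried over unchanged from 5 because its C–O bond is never broken; C3 is set with net retention by the double inversion and, should the allyl complex equilibrate by π–σ–π isomerisation, by the preference of the closing ring for aryl and vinyl trans. The ester-bearing carbon (C4) is not controlled here and both epimers are expected, which is harmless because step 6 equilibrates this centre. The step needs chemoselectivity for conjugate O-addition over acyl transfer to the alkoxide and over palladium-mediated hydride shift of the zwitterion to an aryl ketone, which the excess of unhindered acrylate and a chelating diphosphine at mild temperature are meant to secure.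

Step 5
Reactants: 7 methyl (3RS,4S,5S)-5-Ar-4-ethenyloxolane-3-carboxylate
Product: 9 methyl (3RS,4R,5S)-5-Ar-4-(hydroxymethyl)oxolane-3-carboxylate, via aldehyde 8 (not isolated)
Conditions: O3, CH2Cl2/MeOH (4:1), Sudan Red 7B (indicator), −78 °C; then NaBH4, −78 → 0 °C
Reagents that add atoms: ozone, [O-][O+]=O
Why: Ozonolysis with reductive work-up: the terminal alkene reacts far faster than the arene (the dye marks the end point) and NaBH4 reduces the ozonolysis products to the primary alcohol without touching the methyl ester, so the vinyl helper becomes the hydroxymethyl group with C3 unchanged (any cis epimer that already lactonises to 10 is carried along).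

Step 6
Reactants: 9 methyl (3RS,4R,5S)-5-Ar-4-(hydroxymethyl)oxolane-3-carboxylate
Product: 10 (1R,5R,6S)-6-Ar-3,7-dioxabicyclo[3.3.0]octan-2-one (cis-fused lactone, aryl exo)
Conditions: DBU (2 equiv), toluene, 100 °C
Reagents that add atoms: none
Why: Epimerisation–lactonisation under thermodynamic control: only the epimer with ester and hydroxymethyl cis can close the bicyclo[3.3.0] γ-lactone (a trans-fused one is too strained), so DBU-mediated equilibration α to the ester, with methanol leaving the hot toluene, should funnel both epimers into the cis-fused lactone and thereby set C4 cis to C3.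

Step 7
Reactants: 11 4-bromo-2,6-dimethoxyphenol
Product: 12 (4-bromo-2,6-dimethoxyphenoxy)tri(propan-2-yl)silane
Conditions: TIPSCl (1.2 equiv), imidazole (2.5 equiv), DMF, rt
Reagents that add atoms: chlorotri(propan-2-yl)silane (TIPSCl), CC(C)[Si](Cl)(C(C)C)C(C)C
Why: Silyl ether formation on the phenol, giving an aryl bromide that tolerates bromine–lithium exchange and carries the same fluoride-labile group as the other ring.

Step 8
Reactants: 10 (1R,5R,6S)-6-Ar-3,7-dioxabicyclo[3.3.0]octan-2-one; 12 (4-bromo-2,6-dimethoxyphenoxy)tri(propan-2-yl)silane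
Product: 14 Ar[(3R,4R,5S)-5-Ar-4-(hydroxymethyl)oxolan-3-yl]methanone (bis-silyl ether of the target), via aryllithium 13 (not isolated)
Conditions: 12 (1.3 equiv), n-BuLi (1.25 equiv), THF, −78 °C; then 10, THF, −78 °C; aq. NH4Cl, −78 °C → rt
Reagents that add atoms: none
Why: Bromine–lithium exchange, then single addition of the aryllithium to the γ-lactone carbonyl: the lithium hemiketalate is stable at −78 °C, so no second addition should occur and the ketone and the free hydroxymethyl group appear together on protonation, with the lactone-derived cis stereocentre α to the new ketone never exposed to base.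

Step 9
Reactants: 14 Ar[(3R,4R,5S)-5-Ar-4-(hydroxymethyl)oxolan-3-yl]methanone
Product: 15 ciwujiatone, (4-hydroxy-3,5-dimethoxyphenyl)[(3R,4R,5S)-5-(4-hydroxy-3,5-dimethoxyphenyl)-4-(hydroxymethyl)oxolan-3-yl]methanone
Conditions: Bu4NF (2.4 equiv), AcOH (2.6 equiv), THF, 0 °C
Reagents that add atoms: none
Why: Fluoride-induced cleavage of both aryl silyl ethers, buffered with acetic acid so that neither a phenoxide para to the benzylic ether nor the enolisable centre α to the ketone sees basic conditions.

Compound list
1 | syringaldehyde (4-hydroxy-3,5-dimethoxybenzaldehyde) | COc1cc(C=O)cc(OC)c1O | starting material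
2 | 3,5-dimethoxy-4-[tri(propan-2-yl)silyloxy]benzaldehyde | COc1cc(C=O)cc(OC)c1O[Si](C(C)C)(C(C)C)C(C)C | intermediate
3 | diethyl prop-2-en-1-ylphosphonate | C=CCP(=O)(OCC)OCC | starting material
4 | {4-[(1E)-buta-1,3-dien-1-yl]-2,6-dimethoxyphenoxy}tri(propan-2-yl)silane | C=C/C=C/c1cc(OC)c(O[Si](C(C)C)(C(C)C)C(C)C)c(OC)c1 | intermediate
5 | (2R,3R)-2-{3,5-dimethoxy-4-[tri(propan-2-yl)silyloxy]phenyl}-3-ethenyloxirane | C=C[C@H]1O[C@@H]1c2cc(OC)c(O[Si](C(C)C)(C(C)C)C(C)C)c(OC)c2 | intermediate
6 | methyl prop-2-enoate (methyl acrylate) | C=CC(=O)OC | starting material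
7 | methyl (3RS,4S,5S)-5-{3,5-dimethoxy-4-[tri(propan-2-yl)silyloxy]phenyl}-4-ethenyloxolane-3-carboxylate (epimers at C3) | COC(=O)C1CO[C@H](c2cc(OC)c(O[Si](C(C)C)(C(C)C)C(C)C)c(OC)c2)[C@H]1C=C | intermediate
8 | methyl (3RS,4S,5S)-5-{3,5-dimethoxy-4-[tri(propan-2-yl)silyloxy]phenyl}-4-formyloxolane-3-carboxylate (epimers at C3) | COC(=O)C1CO[C@H](c2cc(OC)c(O[Si](C(C)C)(C(C)C)C(C)C)c(OC)c2)[C@H]1C=O | intermediate (not isolated)
9 | methyl (3RS,4R,5S)-5-{3,5-dimethoxy-4-[tri(propan-2-yl)silyloxy]phenyl}-4-(hydroxymethyl)oxolane-3-carboxylate (epimers at C3) | COC(=O)C1CO[C@H](c2cc(OC)c(O[Si](C(C)C)(C(C)C)C(C)C)c(OC)c2)[C@H]1CO | intermediate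
10 | (1R,5R,6S)-6-{3,5-dimethoxy-4-[tri(propan-2-yl)silyloxy]phenyl}-3,7-dioxabicyclo[3.3.0]octan-2-one | O=C3[C@H]2CO[C@H](c4cc(OC)c(O[Si](C(C)C)(C(C)C)C(C)C)c(OC)c4)[C@H]2CO3 | intermediate
11 | 4-bromo-2,6-dimethoxyphenol | COc1cc(Br)cc(OC)c1O | starting material
12 | (4-bromo-2,6-dimethoxyphenoxy)tri(propan-2-yl)silane | COc1cc(Br)cc(OC)c1O[Si](C(C)C)(C(C)C)C(C)C | intermediate
13 | {3,5-dimethoxy-4-[tri(propan-2-yl)silyloxy]phenyl}lithium | [Li]c1cc(OC)c(O[Si](C(C)C)(C(C)C)C(C)C)c(OC)c1 | intermediate (not isolated)
14 | {3,5-dimethoxy-4-[tri(propan-2-yl)silyloxy]phenyl}[(3R,4R,5S)-5-{3,5-dimethoxy-4-[tri(propan-2-yl)silyloxy]phenyl}-4-(hydroxymethyl)oxolan-3-yl]methanone | COc1cc(C(=O)[C@H]2CO[C@H](c3cc(OC)c(O[Si](C(C)C)(C(C)C)C(C)C)c(OC)c3)[C@H]2CO)cc(OC)c1O[Si](C(C)C)(C(C)C)C(C)C | intermediate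
15 | ciwujiatone, (4-hydroxy-3,5-dimethoxyphenyl)[(3R,4R,5S)-5-(4-hydroxy-3,5-dimethoxyphenyl)-4-(hydroxymethyl)oxolan-3-yl]methanone | COc1cc(C(=O)[C@H]2CO[C@H](c3cc(OC)c(O)c(OC)c3)[C@H]2CO)cc(OC)c1O | target

Total step count: 9. Longest linear sequence: 8 steps (1, 2, 3, 4, 5, 6, 8, 9).

Steps most likely to fail

Step 4 (proposed new method). The conjugate O-addition to a singly activated acrylate may be too slow. The zwitterion would then be lost by palladium-mediated hydride shift to an aryl allyl ketone, by closure of the alkoxide onto the distal allyl terminus, or by acyl transfer from the acrylate to the alkoxide. The fallback keeps the disconnection but uses the acceptor class on which this palladium cycloaddition is established; it sets out from 5 and comes back at 10. Under the conditions of step 4, 5 and diethyl methylidenemalonate (a 1,1-diester-activated alkene, added slowly to hold back its anionic oligomerisation) should give the oxolane-3,3-diester F1, which has no stereocentre at C4. Ozonolysis with NaBH4 work-up as in step 5 should lead through the aldehyde diester F2 and the hydroxy diester F3, whose hydroxymethyl group closes onto the cis ester, to the lactone ester F4. Krapcho dealkoxycarbonylation (LiCl, wet DMSO, 140 °C) then removes the remaining ester, and protonation of the lactone enolate can only give the cis-fused lactone 10. If chloride at this temperature takes off the aryl silyl ether, TIPSCl/imidazole puts it back.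

Step 3. Discrimination between the two alkenes of the diene or between its faces may be incomplete, and the electron-rich benzylic oxirane may open under traces of acid during isolation. The fallback is a Sharpless asymmetric epoxidation route that sets out from 2 and comes back at 5. Horner–Wadsworth–Emmons reaction of 2 with triethyl phosphonoacetate (NaH, THF) gives the E-cinnamate F5, and i-Bu2AlH reduction gives the allylic alcohol F6. Epoxidation with Ti(OiPr)4, D-(−)-diethyl tartrate and t-BuOOH (4 Å sieves, CH2Cl2, −20 °C) gives the (2R,3R)-epoxy alcohol F7. Parikh–Doering oxidation (SO3·pyridine, DMSO, i-Pr2NEt) gives the epoxy aldehyde F8, and Wittig methylenation with Ph3P=CH2 gives 5.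

Step 8. The tetrahedral intermediate may collapse early and take up a second aryllithium, or the aryllithium may deprotonate the lactone instead of adding. The fallback goes through a Weinreb amide, which cannot add twice; it sets out from 10 and comes back at 15. Aminolysis of 10 with MeNH(OMe)·HCl/AlMe3 gives the hydroxy Weinreb amide F9, and silylation (Et3SiCl, imidazole) gives the triethylsilyl ether F10. Addition of aryllithium 13 at −78 °C gives, from its stable chelate, the silylated ketone F11, and Bu4NF/AcOH removes the three silyl groups to give 15.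

Further compounds
F1 | step 4 | diethyl (4S,5S)-5-{3,5-dimethoxy-4-[tri(propan-2-yl)silyloxy]phenyl}-4-ethenyloxolane-3,3-dicarboxylate | CCOC(=O)C1(C(=O)OCC)CO[C@H](c2cc(OC)c(O[Si](C(C)C)(C(C)C)C(C)C)c(OC)c2)[C@H]1C=C
F2 | step 4 | diethyl (4S,5S)-5-{3,5-dimethoxy-4-[tri(propan-2-yl)silyloxy]phenyl}-4-formyloxolane-3,3-dicarboxylate | CCOC(=O)C1(C(=O)OCC)CO[C@H](c2cc(OC)c(O[Si](C(C)C)(C(C)C)C(C)C)c(OC)c2)[C@H]1C=O
F3 | step 4 | diethyl (4R,5S)-5-{3,5-dimethoxy-4-[tri(propan-2-yl)silyloxy]phenyl}-4-(hydroxymethyl)oxolane-3,3-dicarboxylate | CCOC(=O)C1(C(=O)OCC)CO[C@H](c2cc(OC)c(O[Si](C(C)C)(C(C)C)C(C)C)c(OC)c2)[C@H]1CO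
F4 | step 4 | ethyl (1R,5R,6S)-6-{3,5-dimethoxy-4-[tri(propan-2-yl)silyloxy]phenyl}-2-oxo-3,7-dioxabicyclo[3.3.0]octane-1-carboxylate | O=C3[C@@]2(C(=O)OCC)CO[C@H](c4cc(OC)c(O[Si](C(C)C)(C(C)C)C(C)C)c(OC)c4)[C@H]2CO3
F5 | step 3 | ethyl (2E)-3-{3,5-dimethoxy-4-[tri(propan-2-yl)silyloxy]phenyl}prop-2-enoate | CCOC(=O)/C=C/c1cc(OC)c(O[Si](C(C)C)(C(C)C)C(C)C)c(OC)c1
F6 | step 3 | (2E)-3-{3,5-dimethoxy-4-[tri(propan-2-yl)silyloxy]phenyl}prop-2-en-1-ol | OC/C=C/c1cc(OC)c(O[Si](C(C)C)(C(C)C)C(C)C)c(OC)c1
F7 | step 3 | [(2R,3R)-3-{3,5-dimethoxy-4-[tri(propan-2-yl)silyloxy]phenyl}oxiran-2-yl]methanol | OC[C@H]1O[C@@H]1c2cc(OC)c(O[Si](C(C)C)(C(C)C)C(C)C)c(OC)c2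
F8 | step 3 | (2S,3R)-3-{3,5-dimethoxy-4-[tri(propan-2-yl)silyloxy]phenyl}oxirane-2-carbaldehyde | O=C[C@H]1O[C@@H]1c2cc(OC)c(O[Si](C(C)C)(C(C)C)C(C)C)c(OC)c2
F9 | step 8 | (3R,4R,5S)-5-{3,5-dimethoxy-4-[tri(propan-2-yl)silyloxy]phenyl}-4-(hydroxymethyl)-N-methoxy-N-methyloxolane-3-carboxamide | CON(C)C(=O)[C@H]1CO[C@H](c2cc(OC)c(O[Si](C(C)C)(C(C)C)C(C)C)c(OC)c2)[C@H]1CO
F10 | step 8 | (3R,4R,5S)-5-{3,5-dimethoxy-4-[tri(propan-2-yl)silyloxy]phenyl}-N-methoxy-N-methyl-4-[(triethylsilyloxy)methyl]oxolane-3-carboxamide | CON(C)C(=O)[C@H]1CO[C@H](c2cc(OC)c(O[Si](C(C)C)(C(C)C)C(C)C)c(OC)c2)[C@H]1CO[Si](CC)(CC)CC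
F11 | step 8 | {3,5-dimethoxy-4-[tri(propan-2-yl)silyloxy]phenyl}[(3R,4R,5S)-5-{3,5-dimethoxy-4-[tri(propan-2-yl)silyloxy]phenyl}-4-[(triethylsilyloxy)methyl]oxolan-3-yl]methanone | COc1cc(C(=O)[C@H]2CO[C@H](c3cc(OC)c(O[Si](C(C)C)(C(C)C)C(C)C)c(OC)c3)[C@H]2CO[Si](CC)(CC)CC)cc(OC)c1O[Si](C(C)C)(C(C)C)C(C)C
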